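The route rests on disconnecting the C5–C6 bond of the cyclopentane ring. The unsubstituted C6 methylene lies between the oxygenated C7 and the allylic ring-fusion methine C5, so a rhodium carbene at C6, generated from a C7 diazoketone, can insert into a C5–H bond of a monocyclic dihydropyranone. This single operation closes the five-membered ring, forms C5–C6 and sets C5 cis to C9. The precursor is an enol lactone (C1 lactone carbonyl, C3=C4 bearing the C11 ester) whose C9 carries the fully substituted C8 with a silyloxy group, the silyloxymethyl C10 and the diazoacetyl unit C7–C6; C8 and C9 are set by one catalytic aldol addition. Iridoid numbering is used throughout.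

Key step: step 9

Remarks on the chemistry
- Numbering: C1 acyl acetal carbon, O2, C3=C4 (C4 bears C11), C5 and C9 ring fusion, C6, C7, C8 (bears C10); beta is the face of H5 and H9. In the monocyclic compounds, pyranone positions 2, 3, 4, 5, 6 are iridoid C1, C9, C5, C4, C3.
- Target configuration: C1–O-acyl beta, H5 and H9 beta, C7–O beta, C8–OH alpha, C10 beta, i.e. (1S,5S,7S,8R,9S) with an (R)-3-methylpentanoyl and a Z-coumaroyl group.
- Assumption: the hemiacetal formed in step 12 is an interconverting mixture of C1 anomers and is drawn as the beta anomer.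
- Design choices:
  (a) O10 carries a tert-butyldiphenylsilyl group, which makes the oxygen lying 1,5 to the carbene bulky and weakly basic and survives selective removal of the C8 triethylsilyl ether.
  (b) C7 is set directly by hydroxyl-directed reduction from the C8 hydroxyl. Hydride attack on the convex beta face would give the 7-alpha alcohol and would then demand an SN2 inversion at a neopentylic carbinol.
  (c) The primary C11 hydroxyl is silylated before C1 is acylated, since it would otherwise react ahead of the hemiacetal.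

Step 1
Reactants: 1 methyl coumalate
Product: 2 methyl 2-oxo-3,4-dihydro-2H-pyran-5-carboxylate
Conditions: H2 (1 atm, stopped after 1 equiv), 5% Pd/C, EtOAc, rt
Reagents that add atoms: none
Why: Chemoselective catalytic hydrogenation, in which the unsubstituted cis-disubstituted C9=C5 alkene should be saturated much faster than the trisubstituted push–pull C3=C4 enol-ether acrylate, so that the enol lactone is kept.

Step 2
Reactants: 2 methyl 2-oxo-3,4-dihydro-2H-pyran-5-carboxylate
Product: 3 methyl 6-(trimethylsilyloxy)-4H-pyran-3-carboxylate (cyclic silyl ketene acetal, used crude)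
Conditions: LiN(SiMe3)2, Me3SiCl (in situ quench), THF, −78 °C
Reagents that add atoms: chlorotrimethylsilane, C[Si](C)(C)Cl
Why: Silyl ketene acetal formation by kinetic enolisation, in which the C9 methylene alpha to the lactone carbonyl is the most acidic position and trapping the enolate as it forms at −78 °C prevents ketene-type opening of the enol ester.

Step 3
Reactants: 4 hydroxypyruvic acid
Product: 5 benzyl 3-hydroxy-2-oxopropanoate
Conditions: BnBr, KHCO3, DMF, rt
Reagents that add atoms: benzyl bromide, BrCc1ccccc1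
Why: Carboxylate O-alkylation (SN2), in which only the carboxylate formed with bicarbonate is nucleophilic enough for benzyl bromide, giving an ester that hydrogenolysis can later remove beside the methyl ester.

Step 4
Reactants: 5 benzyl 3-hydroxy-2-oxopropanoate
Product: 6 benzyl 3-(tert-butyldiphenylsilyloxy)-2-oxopropanoate
Conditions: t-BuPh2SiCl, imidazole, CH2Cl2, 0 °C
Reagents that add atoms: tert-butyl(chloro)diphenylsilane, CC(C)(C)[Si](Cl)(c1ccccc1)c1ccccc1
Why: Silylation of a primary alcohol, giving a bulky and weakly basic ether on O10 that should neither bind copper in step 5 nor attack the carbene in step 9.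

Step 5
Reactants: 3 methyl 6-(trimethylsilyloxy)-4H-pyran-3-carboxylate; 6 benzyl 3-(tert-butyldiphenylsilyloxy)-2-oxopropanoate
Product: 8 methyl (3S)-3-[(2R)-1-(benzyloxy)-3-(tert-butyldiphenylsilyloxy)-2-hydroxy-1-oxopropan-2-yl]-2-oxo-3,4-dihydro-2H-pyran-5-carboxylate, via trimethylsilyl ether 7 (not isolated)
Conditions: Cu(OTf)2 (10 mol%), 2,2'-(propane-2,2-diyl)bis[(4S)-4-tert-butyl-4,5-dihydro-1,3-oxazole] (11 mol%), THF, −78 °C; then 1 M HCl, THF, 0 °C
Reagents that add atoms: none
Why: Catalytic enantioselective Mukaiyama aldol addition to an alpha-keto ester held on divalent copper through both carbonyl oxygens, in which the tert-butyl group of the ligand should block the re face so that C9 adds to the si face of the C8 ketone (8R), and the open antiperiplanar transition state that keeps the ring methylene C5 away from the bound ester should give the syn relation of C5 and the C8 oxygen (9S); the acidic work-up cleaves the silyl ether 7.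

Step 6
Reactants: 8 aldol adduct (tertiary alcohol)
Product: 9 methyl (3S)-3-[(2R)-1-(benzyloxy)-3-(tert-butyldiphenylsilyloxy)-1-oxo-2-(triethylsilyloxy)propan-2-yl]-2-oxo-3,4-dihydro-2H-pyran-5-carboxylate
Conditions: Et3SiOTf, 2,6-lutidine, CH2Cl2, −78 to 0 °C
Reagents that add atoms: triethylsilyl trifluoromethanesulfonate, CC[Si](CC)(CC)OS(=O)(=O)C(F)(F)F
Why: Silyl ether formation with a silyl triflate, which the hindered tertiary C8 hydroxyl requires and which is needed because a free alpha-hydroxyl would undergo O–H insertion with the carbene of step 9.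

Step 7
Reactants: 9 benzyl ester
Product: 10 (2R)-3-(tert-butyldiphenylsilyloxy)-2-[(3S)-5-(methoxycarbonyl)-2-oxo-3,4-dihydro-2H-pyran-3-yl]-2-(triethylsilyloxy)propanoic acid
Conditions: H2 (1 atm), 10% Pd/C, EtOAc, rt
Reagents that add atoms: none
Why: Hydrogenolysis of a benzyl ester, which is fast on Pd/C while the trisubstituted push–pull alkene (the one that survives step 1), the silyl ethers and the methyl ester should be inert under these neutral conditions.

Step 8
Reactants: 10 carboxylic acid
Product: 12 methyl (3S)-3-[(2R)-1-(tert-butyldiphenylsilyloxy)-4-diazo-3-oxo-2-(triethylsilyloxy)butan-2-yl]-2-oxo-3,4-dihydro-2H-pyran-5-carboxylate, via acid chloride 11 (not isolated)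
Conditions: 1-chloro-N,N,2-trimethylprop-1-en-1-amine, CH2Cl2, 0 °C to rt; then Me3SiCHN2, MeCN/THF, 0 °C
Reagents that add atoms: (trimethylsilyl)diazomethane, C[Si](C)(C)C=[N+]=[N-] (supplies C6 and both nitrogens); 1-chloro-N,N,2-trimethylprop-1-en-1-amine, CC(C)=C(Cl)N(C)C (supplies only the chlorine of intermediate 11)
Why: Neutral acid chloride formation followed by acylation of a diazoalkane (diazoketone synthesis), in which the alpha-chloroenamine activates the hindered silyloxy acid without free HCl and the diazo carbon then attacks the acyl chloride, C8 having no hydrogen from which a ketene could form.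

Step 9
Reactants: 12 diazoketone
Product: 13 methyl (4aS,7R,7aS)-7-[(tert-butyldiphenylsilyloxy)methyl]-1,6-dioxo-7-(triethylsilyloxy)-1,4a,5,6,7,7a-hexahydrocyclopenta[c]pyran-4-carboxylate
Conditions: Rh2(OAc)4 (1 mol%), CH2Cl2, rt, slow addition of 12 at high dilution
Reagents that add atoms: none
Why: Rh2(OAc)4 expels N2 from 12 and gives an electrophilic rhodium carbene at C6, which inserts into a C5–H bond through a concerted three-centre transition state with retention at C5. The closest known reaction type is the Rh2(OAc)4-catalysed 1,5 C–H insertion of alpha-diazoketones that gives cyclopentanones. The cyclopentanone (C5–C6–C7–C8–C9) closes by 1,5-insertion, and the two hydrogens on C5 are the only carbon-bound hydrogens in the 1,5 position because C1 is a carbonyl carbon and C8 is fully substituted. The new stereocentre C5 is controlled by C9: the tether on C9 should engage the C5 hydrogen on its own face, since a trans fusion onto the flattened enol-lactone ring is far more strained, so H5 and H9 end up cis. The step needs insertion at C5–H to win over cyclopropanation of C3=C4, ylide formation at the C1 carbonyl oxygen or at O10, and O–H insertion. This is secured by the C4 ester (electron-poor push–pull alkene), the weakly basic oxygens of an enol-ester carbonyl and of a bulky tert-butyldiphenylsilyl ether, the silylated C8 oxygen, the allylic activation of C5–H through conjugation with O2, and slow addition at high dilution.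

Step 10
Reactants: 13 bicyclic ketone
Product: 14 methyl (4aS,7R,7aS)-7-[(tert-butyldiphenylsilyloxy)methyl]-7-hydroxy-1,6-dioxo-1,4a,5,6,7,7a-hexahydrocyclopenta[c]pyran-4-carboxylate
Conditions: HF·pyridine, pyridine, THF, 0 °C to rt
Reagents that add atoms: none
Why: Selective desilylation with buffered HF·pyridine, in which a triethylsilyl ether is cleaved much faster than a tert-butyldiphenylsilyl ether and the non-nucleophilic medium should leave the enol lactone and the alpha-ketol untouched.

Step 11
Reactants: 14 alpha-hydroxy ketone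
Product: 15 methyl (4aS,6S,7R,7aS)-7-[(tert-butyldiphenylsilyloxy)methyl]-6,7-dihydroxy-1-oxo-1,4a,5,6,7,7a-hexahydrocyclopenta[c]pyran-4-carboxylate
Conditions: Me4NBH(OAc)3, MeCN/AcOH (1:1), −20 to 0 °C
Reagents that add atoms: none
Why: Hydroxyl-directed triacetoxyborohydride reduction (Evans–Saksena reduction), in which exchange of an acetate on boron for the alpha-face C8 hydroxyl should deliver hydride intramolecularly to the alpha face of C7 and place the new hydroxyl on the beta face, trans to the C8 hydroxyl (7S), while lactone and ester are inert to this mild hydride.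

Step 12
Reactants: 15 diol lactone
Product: 16 (1R,4aS,6S,7R,7aS)-7-[(tert-butyldiphenylsilyloxy)methyl]-4-(hydroxymethyl)-1,4a,5,6,7,7a-hexahydrocyclopenta[c]pyran-1,6,7-triol (used crude)
Conditions: i-Bu2AlH (7 equiv), CH2Cl2, −78 °C; aq. KNaC4H4O6 (sodium potassium tartrate)
Reagents that add atoms: none
Why: Hydride reduction with i-Bu2AlH, in which the lactone should stop at the aluminium hemiacetal that is stable at −78 °C until work-up, as in the reduction of iridoid enol lactones to lactols, while the beta-alkoxyacrylate ester is taken by 1,2-reduction to the allylic C11 alcohol.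

Step 13
Reactants: 16 hemiacetal tetraol
Product: 17 (1R,4aS,6S,7R,7aS)-4-[(tert-butyldimethylsilyloxy)methyl]-7-[(tert-butyldiphenylsilyloxy)methyl]-1,4a,5,6,7,7a-hexahydrocyclopenta[c]pyran-1,6,7-triol
Conditions: t-BuMe2SiCl (1.05 equiv), imidazole, DMF, −20 °C
Reagents that add atoms: tert-butyl(chloro)dimethylsilane, CC(C)(C)[Si](C)(C)Cl
Why: Selective silylation of a primary alcohol, in which one equivalent of silyl chloride at low temperature should take the unhindered allylic C11 hydroxyl ahead of the hemiacetal, the neopentylic secondary C7 hydroxyl and the tertiary C8 hydroxyl, as in the primary-selective silylation of free sugars.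

Step 14
Reactants: 17 hemiacetal; 18 (R)-3-methylpentanoic acid
Product: 20 (1S,4aS,6S,7R,7aS)-4-[(tert-butyldimethylsilyloxy)methyl]-7-[(tert-butyldiphenylsilyloxy)methyl]-6,7-dihydroxy-1,4a,5,6,7,7a-hexahydrocyclopenta[c]pyran-1-yl (3R)-3-methylpentanoate, via (R)-3-methylpentanoyl chloride 19 (not isolated)
Conditions: 18, (COCl)2, cat. DMF, CH2Cl2, 0 °C to rt, evaporation; then 17, pyridine, DMAP (5 mol%), CH2Cl2, −40 °C
Reagents that add atoms: oxalyl chloride, ClC(=O)C(=O)Cl (supplies only the chlorine of intermediate 19)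
Why: Anomeric O-acylation with an acyl chloride, in which the hemiacetal hydroxyl is the most acidic and most readily acylated hydroxyl left and, because the anomers interconvert by ring opening in pyridine, the ester should settle on the beta face of C1, trans to the fully substituted C8 and axial for anomeric stabilisation (1S).

Step 15
Reactants: 21 4-hydroxybenzaldehyde
Product: 22 4-(triisopropylsilyloxy)benzaldehyde
Conditions: i-Pr3SiCl, imidazole, DMF, rt
Reagents that add atoms: chlorotriisopropylsilane, CC(C)[Si](Cl)(C(C)C)C(C)C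
Why: Silylation of a phenol, which masks the acidic hydroxyl for the olefination with a group hindered enough to survive the cold saponification of step 17.

Step 16
Reactants: 22 4-(triisopropylsilyloxy)benzaldehyde
Product: 23 methyl (2Z)-3-[4-(triisopropylsilyloxy)phenyl]prop-2-enoate
Conditions: (CF3CH2O)2P(O)CH2CO2Me, KN(SiMe3)2, 18-crown-6, THF, −78 °C
Reagents that add atoms: methyl bis(2,2,2-trifluoroethyl)phosphonoacetate, COC(=O)CP(=O)(OCC(F)(F)F)OCC(F)(F)F
Why: Still–Gennari olefination, in which the electron-poor phosphonate eliminates rapidly from the kinetically formed adduct of its dissociated potassium anion and so should give the Z-alkene.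

Step 17
Reactants: 23 Z-methyl ester
Product: 24 (2Z)-3-[4-(triisopropylsilyloxy)phenyl]prop-2-enoic acid
Conditions: LiOH, THF/H2O, 0 °C; then 1 M HCl to pH 4, 0 °C; exclusion of light
Reagents that add atoms: lithium hydroxide, [Li+].[OH-]
Why: Saponification, in which hydroxide attacks the unhindered methyl ester carbonyl at 0 °C while the Z double bond and the hindered aryl silyl ether should be retained.

Step 18
Reactants: 20 C1 ester with free C7 hydroxyl; 24 Z-acid
Product: 25 (1S,4aS,6S,7R,7aS)-4-[(tert-butyldimethylsilyloxy)methyl]-7-[(tert-butyldiphenylsilyloxy)methyl]-7-hydroxy-6-({(2Z)-3-[4-(triisopropylsilyloxy)phenyl]prop-2-enoyl}oxy)-1,4a,5,6,7,7a-hexahydrocyclopenta[c]pyran-1-yl (3R)-3-methylpentanoate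
Conditions: EDC·HCl, DMAP (0.3 equiv), CH2Cl2, 0 °C to rt, exclusion of light
Reagents that add atoms: none
Why: Steglich esterification, which acylates the secondary C7 hydroxyl with retention at C7 while the tertiary C8 hydroxyl is too hindered to compete, and in which low temperature, sub-stoichiometric DMAP and darkness should protect the Z-alkene.

Step 19
Reactants: 25 fully protected target
Product: 26 (1S,4aS,6S,7R,7aS)-7-hydroxy-4,7-bis(hydroxymethyl)-6-{[(2Z)-3-(4-hydroxyphenyl)prop-2-enoyl]oxy}-1,4a,5,6,7,7a-hexahydrocyclopenta[c]pyran-1-yl (3R)-3-methylpentanoate (CNP0217341.1)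
Conditions: Bu4NF/AcOH (1:1), THF, 0 °C to rt, exclusion of light
Reagents that add atoms: none
Why: Fluoride-mediated desilylation buffered with acetic acid, which should cleave the aryl, the allylic primary and the neopentylic primary silyl ethers while the near-neutral medium avoids acid-promoted ionisation of the C1 acyl acetal and enol ether and base-promoted migration of the C7 ester to O10.

Compound list
1 | methyl coumalate | COC(=O)C1=COC(=O)C=C1 | starting material
2 | methyl 2-oxo-3,4-dihydro-2H-pyran-5-carboxylate | COC(=O)C1=COC(=O)CC1 | intermediate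
3 | methyl 6-(trimethylsilyloxy)-4H-pyran-3-carboxylate | COC(=O)C1=COC(O[Si](C)(C)C)=CC1 | intermediate
4 | hydroxypyruvic acid | OCC(=O)C(=O)O | starting material
5 | benzyl 3-hydroxy-2-oxopropanoate | OCC(=O)C(=O)OCc1ccccc1 | intermediate
6 | benzyl 3-(tert-butyldiphenylsilyloxy)-2-oxopropanoate | CC(C)(C)[Si](OCC(=O)C(=O)OCc1ccccc1)(c1ccccc1)c1ccccc1 | intermediate
7 | trimethylsilyl ether of aldol adduct 8 (not isolated) | O=C1OC=C(C(=O)OC)C[C@H]1[C@@](O[Si](C)(C)C)(CO[Si](c2ccccc2)(c2ccccc2)C(C)(C)C)C(=O)OCc2ccccc2 | intermediate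
8 | methyl (3S)-3-[(2R)-1-(benzyloxy)-3-(tert-butyldiphenylsilyloxy)-2-hydroxy-1-oxopropan-2-yl]-2-oxo-3,4-dihydro-2H-pyran-5-carboxylate | O=C1OC=C(C(=O)OC)C[C@H]1[C@@](O)(CO[Si](c2ccccc2)(c2ccccc2)C(C)(C)C)C(=O)OCc2ccccc2 | intermediate
9 | C8 triethylsilyl ether of 8 | O=C1OC=C(C(=O)OC)C[C@H]1[C@@](O[Si](CC)(CC)CC)(CO[Si](c2ccccc2)(c2ccccc2)C(C)(C)C)C(=O)OCc2ccccc2 | intermediate
10 | (2R)-3-(tert-butyldiphenylsilyloxy)-2-[(3S)-5-(methoxycarbonyl)-2-oxo-3,4-dihydro-2H-pyran-3-yl]-2-(triethylsilyloxy)propanoic acid | O=C1OC=C(C(=O)OC)C[C@H]1[C@@](O[Si](CC)(CC)CC)(CO[Si](c2ccccc2)(c2ccccc2)C(C)(C)C)C(=O)O | intermediate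
11 | acid chloride of 10 (not isolated) | O=C1OC=C(C(=O)OC)C[C@H]1[C@@](O[Si](CC)(CC)CC)(CO[Si](c2ccccc2)(c2ccccc2)C(C)(C)C)C(=O)Cl | intermediate
12 | diazoketone, methyl (3S)-3-[(2R)-1-(tert-butyldiphenylsilyloxy)-4-diazo-3-oxo-2-(triethylsilyloxy)butan-2-yl]-2-oxo-3,4-dihydro-2H-pyran-5-carboxylate | O=C1OC=C(C(=O)OC)C[C@H]1[C@@](O[Si](CC)(CC)CC)(CO[Si](c2ccccc2)(c2ccccc2)C(C)(C)C)C(=O)C=[N+]=[N-] | intermediate
13 | cis-fused C7 ketone, methyl (4aS,7R,7aS)-7-[(tert-butyldiphenylsilyloxy)methyl]-1,6-dioxo-7-(triethylsilyloxy)-1,4a,5,6,7,7a-hexahydrocyclopenta[c]pyran-4-carboxylate | O=C1OC=C(C(=O)OC)[C@H]2CC(=O)[C@](O[Si](CC)(CC)CC)(CO[Si](c3ccccc3)(c3ccccc3)C(C)(C)C)[C@@H]12 | intermediate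
14 | C8 alcohol of 13 (alpha-hydroxy ketone) | O=C1OC=C(C(=O)OC)[C@H]2CC(=O)[C@](O)(CO[Si](c3ccccc3)(c3ccccc3)C(C)(C)C)[C@@H]12 | intermediate
15 | 7-beta,8-alpha-diol lactone, methyl (4aS,6S,7R,7aS)-7-[(tert-butyldiphenylsilyloxy)methyl]-6,7-dihydroxy-1-oxo-1,4a,5,6,7,7a-hexahydrocyclopenta[c]pyran-4-carboxylate | O=C1OC=C(C(=O)OC)[C@H]2C[C@H](O)[C@](O)(CO[Si](c3ccccc3)(c3ccccc3)C(C)(C)C)[C@@H]12 | intermediate
16 | hemiacetal with free C11, C7 and C8 hydroxyls (beta anomer drawn) | O[C@@H]1OC=C(CO)[C@H]2C[C@H](O)[C@](O)(CO[Si](c3ccccc3)(c3ccccc3)C(C)(C)C)[C@@H]12 | intermediate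
17 | C11 tert-butyldimethylsilyl ether of 16 | O[C@@H]1OC=C(CO[Si](C)(C)C(C)(C)C)[C@H]2C[C@H](O)[C@](O)(CO[Si](c3ccccc3)(c3ccccc3)C(C)(C)C)[C@@H]12 | intermediate
18 | (R)-3-methylpentanoic acid | CC[C@@H](C)CC(=O)O | starting material
19 | (R)-3-methylpentanoyl chloride (not isolated) | CC[C@@H](C)CC(=O)Cl | intermediate
20 | C1 beta (3R)-3-methylpentanoate with free C7 and C8 hydroxyls | CC[C@@H](C)CC(=O)O[C@@H]1OC=C(CO[Si](C)(C)C(C)(C)C)[C@H]2C[C@H](O)[C@](O)(CO[Si](c3ccccc3)(c3ccccc3)C(C)(C)C)[C@@H]12 | intermediate
21 | 4-hydroxybenzaldehyde | O=Cc1ccc(O)cc1 | starting material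
22 | 4-(triisopropylsilyloxy)benzaldehyde | O=Cc1ccc(O[Si](C(C)C)(C(C)C)C(C)C)cc1 | intermediate
23 | methyl (2Z)-3-[4-(triisopropylsilyloxy)phenyl]prop-2-enoate | COC(=O)/C=C\c1ccc(O[Si](C(C)C)(C(C)C)C(C)C)cc1 | intermediate
24 | (2Z)-3-[4-(triisopropylsilyloxy)phenyl]prop-2-enoic acid | OC(=O)/C=C\c1ccc(O[Si](C(C)C)(C(C)C)C(C)C)cc1 | intermediate
25 | tris-silylated target | CC[C@@H](C)CC(=O)O[C@@H]1OC=C(CO[Si](C)(C)C(C)(C)C)[C@H]2C[C@H](OC(=O)/C=C\c3ccc(O[Si](C(C)C)(C(C)C)C(C)C)cc3)[C@](O)(CO[Si](c3ccccc3)(c3ccccc3)C(C)(C)C)[C@@H]12 | intermediate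
26 | CNP0217341.1 | CC[C@@H](C)CC(=O)O[C@@H]1OC=C(CO)[C@H]2C[C@H](OC(=O)/C=C\c3ccc(O)cc3)[C@](O)(CO)[C@@H]12 | target

Total step count: 19. Longest linear sequence: 14 steps (steps 1, 2, 5 to 14, 18, 19).

Steps most likely to fail

Step 9 (carbene C–H insertion). The carbene may be intercepted before it reaches C5–H: capture by the C1 carbonyl oxygen or by O10 to give ylides, or addition to C3=C4. It may also insert with poor control of the ring fusion. The fallback sets out from acid 10 and comes back at ketone 13. It replaces the unstabilised carbene by a stabilised acceptor/acceptor carbene, the substrate class for which 1,5 C–H insertion to cyclopentanones is most selective. Acid 10 is activated with 1,1'-carbonyldiimidazole and condensed with Mg(O2CCH2CO2Bn)2 to give the benzyl beta-keto ester F1. Diazo transfer from 4-acetamidobenzenesulfonyl azide (Et3N, MeCN) gives the alpha-diazo-beta-keto ester F2. Rh2(OAc)4 in CH2Cl2 should then give the bicyclic beta-keto ester F3. Hydrogenolysis (H2, Pd/C, EtOAc) gives the beta-keto acid F4, which loses CO2 on gentle warming to give 13.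

Step 5 (aldol addition). Facial discrimination at the ketone or the simple diastereoselection may be poor, because the silyloxymethyl ketone and the cyclic ketene acetal both lie outside the best-established substrate range. The labile 4H-pyran ketene acetal may also decompose before it adds. The fallback sets out from enol lactone 2 and comes back at aldol adduct 8. It uses an open-chain thioester ketene acetal, the nucleophile class for which this copper catalyst is established, and closes the lactone afterwards. Ethanethiol with catalytic Et3N opens 2 to the S-ethyl thioester F5 (formyl ester, enol form). LiN(SiMe3)2 (2 equiv) with Me3SiCl gives the bis-silylated ketene thioacetal F6. The catalyst of step 5 with keto ester 6 should give the silylated adduct F7 and, after HCl work-up, the thioester aldol adduct F8. AgO2CCF3 then activates the thioester, and the enol oxygen closes the six-membered enol lactone to give 8.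

Step 14 (C1 acylation). Site selectivity between the hemiacetal and the C7 hydroxyl may be poor, and the acyl group may settle partly on the alpha face of C1. The fallback sets out from diol 15 and comes back at 20. It replaces kinetic discrimination by a temporary protecting group. Et3SiCl with imidazole silylates only the secondary C7 hydroxyl and gives the C7 triethylsilyl ether F9. i-Bu2AlH as in step 12 gives the hemiacetal F10. t-BuMe2SiCl as in step 13 gives the C11 silyl ether F11. Acylation with 19 as in step 14, now with the hemiacetal as the only reactive hydroxyl, gives the C1 ester F12. HF·pyridine with pyridine at 0 °C removes the secondary triethylsilyl group selectively and gives 20.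

Further compounds
F1 | step 9 | benzyl beta-keto ester from 10 (C7 ketone extended by CH2CO2Bn) | O=C1OC=C(C(=O)OC)C[C@H]1[C@@](O[Si](CC)(CC)CC)(CO[Si](c2ccccc2)(c2ccccc2)C(C)(C)C)C(=O)CC(=O)OCc2ccccc2
F2 | step 9 | alpha-diazo-beta-keto benzyl ester | O=C1OC=C(C(=O)OC)C[C@H]1[C@@](O[Si](CC)(CC)CC)(CO[Si](c2ccccc2)(c2ccccc2)C(C)(C)C)C(=O)C(=[N+]=[N-])C(=O)OCc2ccccc2
F3 | step 9 | bicyclic beta-keto ester, 13 with a benzyloxycarbonyl group on C6 (C6 epimers) | O=C1OC=C(C(=O)OC)[C@H]2C(C(=O)OCc3ccccc3)C(=O)[C@](O[Si](CC)(CC)CC)(CO[Si](c3ccccc3)(c3ccccc3)C(C)(C)C)[C@@H]12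
F4 | step 9 | beta-keto acid, 13 with a carboxyl group on C6 | O=C1OC=C(C(=O)OC)[C@H]2C(C(=O)O)C(=O)[C@](O[Si](CC)(CC)CC)(CO[Si](c3ccccc3)(c3ccccc3)C(C)(C)C)[C@@H]12
F5 | step 5 | methyl 5-(ethylsulfanyl)-2-(hydroxymethylidene)-5-oxopentanoate | CCSC(=O)CCC(C(=O)OC)=CO
F6 | step 5 | methyl 5-(ethylsulfanyl)-5-(trimethylsilyloxy)-2-[(trimethylsilyloxy)methylidene]pent-4-enoate | CCSC(O[Si](C)(C)C)=CCC(C(=O)OC)=CO[Si](C)(C)C
F7 | step 5 | bis-trimethylsilylated thioester aldol adduct | CCSC(=O)[C@@H](CC(C(=O)OC)=CO[Si](C)(C)C)[C@@](O[Si](C)(C)C)(CO[Si](c1ccccc1)(c1ccccc1)C(C)(C)C)C(=O)OCc1ccccc1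
F8 | step 5 | thioester aldol adduct (open-chain form of 8) | CCSC(=O)[C@@H](CC(C(=O)OC)=CO)[C@@](O)(CO[Si](c1ccccc1)(c1ccccc1)C(C)(C)C)C(=O)OCc1ccccc1
F9 | step 14 | C7 triethylsilyl ether of 15 | O=C1OC=C(C(=O)OC)[C@H]2C[C@H](O[Si](CC)(CC)CC)[C@](O)(CO[Si](c3ccccc3)(c3ccccc3)C(C)(C)C)[C@@H]12
F10 | step 14 | C7 triethylsilyl ether of 16 | O[C@@H]1OC=C(CO)[C@H]2C[C@H](O[Si](CC)(CC)CC)[C@](O)(CO[Si](c3ccccc3)(c3ccccc3)C(C)(C)C)[C@@H]12
F11 | step 14 | C7 triethylsilyl ether of 17 | O[C@@H]1OC=C(CO[Si](C)(C)C(C)(C)C)[C@H]2C[C@H](O[Si](CC)(CC)CC)[C@](O)(CO[Si](c3ccccc3)(c3ccccc3)C(C)(C)C)[C@@H]12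
F12 | step 14 | C7 triethylsilyl ether of 20 | CC[C@@H](C)CC(=O)O[C@@H]1OC=C(CO[Si](C)(C)C(C)(C)C)[C@H]2C[C@H](O[Si](CC)(CC)CC)[C@](O)(CO[Si](c3ccccc3)(c3ccccc3)C(C)(C)C)[C@@H]12
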